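Everything rests on one disconnection: the cyclohexene ring of agelasidine C is opened back to all-E geranylgeraniol 1. In one enzymatic operation a protonation-triggered cyclase closes the ring bond C1–C2 and, through one hydride and one methyl shift, creates the quaternary C1, the methine C6 (both stereocentres) and the C2=C3 alkene, giving alcohol 2. The step exploits the 1,2,6-trimethylcyclohex-2-ene ring itself: its C1, C2, C3, C4, C5 and C6 are C10, C15, C14, C13, C12 and C11 of the chain, and the C1 methyl is a former C15 methyl. The precursor is the unprotected tetraene alcohol; three conventional steps then attach the guanidinoethyl sulfone.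

Key step: step 1

Remark on the structures: the six ring carbons are C10–C15 of the chain, so the ring takes three carbons from each of the last two isoprene units and not only from the terminal unit. Chain positions use geranylgeraniol numbering (C1 = CH2OH); ring positions use the numbering of the target ring.

Remark on the precursor: the C1 hydroxyl is left free, because it lies nine carbons from the nearest cationic centre, gives the substrate its polar anchor at the channel mouth, and is the handle for step 2.

Assumption: the target is delivered as the free guanidine drawn (stored as a salt if needed); the cationic stations of step 1 stay enzyme-bound and are treated as mechanism, not as compounds.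

Step 1
Reactants: 1 (2E,6E,10E)-geranylgeraniol
Product: 2 (2E,6E)-3,7-dimethyl-9-[(1S,6R)-1,2,6-trimethylcyclohex-2-en-1-yl]nona-2,6-dien-1-ol
Conditions: engineered squalene–hopene cyclase variant (Alicyclobacillus acidocaldarius scaffold, evolved for monocyclisation with hydride/methyl shift), E. coli whole cells, citrate buffer pH 6.0, 2-hydroxypropyl-β-cyclodextrin, 30 °C
Reagents that add atoms: none
Why: Proposed new method: the acidic aspartate of the cyclase (the DXDD aspartate, Asp376 in the Alicyclobacillus enzyme) protonates C14, the C10=C11 alkene captures the C15 cation, and the resulting C11 cation, which the reshaped pocket keeps away from the C6=C7 alkene and from any base, relaxes by a 1,2-hydride shift (C10 to C11) and a 1,2-methyl shift (C15 to C10) that bring the charge back to C15, beside the aspartate carboxylate, where a C14 proton is removed. The closest known reaction types are squalene–hopene cyclase variants that halt acyclic terpenoids after one ring and class two diterpene cyclases of the halimadienyl diphosphate synthase type, which append the same pair of 1,2-shifts to a cyclisation; their union on geranylgeraniol has not been shown. The one ring closes in a 6-endo-trig cation–olefin mode through a chair fold of C10–C15 (new bond C10–C15, the C1–C2 bond of the ring). Ring C6 (chain C11) is fixed by suprafacial delivery of the axial C10 hydrogen, and ring C1 (chain C10) by migration of the axial C15 methyl, antiperiplanar to that hydrogen, onto the opposite face, so that the two methyls end up cis and the chain trans to the C6 methyl; the absolute sense (1S,6R) is that of the enantiofacial fold the wild-type enzyme uses for ring A of hopene. The step needs initiation at the terminal alkene only, termination after one ring, the two shifts in preference to early proton loss or hydration, and regioselective loss of the ring proton at C14; the substrate contributes its all-E geometry (chair fold, relative configuration), the Markovnikov bias of the isopropylidene end and the polar CH2OH head that holds C1–C9 toward the channel mouth, while the remaining chemoselectivity must come from the evolved pocket.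

Step 2
Reactants: 2 (2E,6E)-3,7-dimethyl-9-[(1S,6R)-1,2,6-trimethylcyclohex-2-en-1-yl]nona-2,6-dien-1-ol
Product: 4 (1S,6R)-1-[(3E,7E)-9-bromo-3,7-dimethylnona-3,7-dien-1-yl]-1,2,6-trimethylcyclohex-2-ene, via allylic mesylate 3 (not isolated)
Conditions: MsCl, Et3N, THF, −40 °C; then LiBr, THF, 0 °C; aqueous work-up, used at once
Reagents that add atoms: lithium bromide, [Li+].[Br-] (methanesulfonyl chloride, CS(=O)(=O)Cl, adds atoms only to intermediate 3)
Why: Mesylation of the primary allylic alcohol and SN2 displacement by bromide under non-acidic conditions is the standard entry to polyprenyl bromides and should leave the three trisubstituted alkenes, their E geometry and both stereocentres untouched.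

Step 3
Reactants: 5 hypotaurine; 6 1H-pyrazole-1-carboxamidine hydrochloride
Product: 7 hypotaurocyamine (2-guanidinoethanesulfinic acid, zwitterion)
Conditions: Na2CO3, degassed H2O, 25 °C, argon; crystallisation from H2O–EtOH
Reagents that add atoms: none
Why: Amidine transfer from a pyrazole carboxamidine to a primary amine in aqueous carbonate (guanylation) is routine for amino acids and amino sulfonic acids, with pyrazole as the leaving group and the sulfinate as a bystander.

Step 4
Reactants: 4 (1S,6R)-1-[(3E,7E)-9-bromo-3,7-dimethylnona-3,7-dien-1-yl]-1,2,6-trimethylcyclohex-2-ene; 7 hypotaurocyamine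
Product: 9 agelasidine C, via agelasidine C hydrobromide 8 (not isolated)
Conditions: DMF–H2O (9:1), 25 °C, argon; then 1 M NaOH, 0 °C, extraction (CHCl3–iPrOH)
Reagents that add atoms: none
Why: S-alkylation of a sulfinate by a primary allylic bromide (SN2) should give the sulfone without allylic transposition, because in zwitterion 7 the guanidine is protonated and not nucleophilic while the soft sulfinate sulfur attacks the soft allylic carbon; cold NaOH then frees the guanidine.

Compound list
1 | (2E,6E,10E)-geranylgeraniol, (2E,6E,10E)-3,7,11,15-tetramethylhexadeca-2,6,10,14-tetraen-1-ol | CC(C)=CCC/C(C)=C/CC/C(C)=C/CC/C(C)=C/CO | starting material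
2 | (2E,6E)-3,7-dimethyl-9-[(1S,6R)-1,2,6-trimethylcyclohex-2-en-1-yl]nona-2,6-dien-1-ol | CC1=CCC[C@@H](C)[C@]1(C)CC/C(C)=C/CC/C(C)=C/CO | intermediate
3 | (2E,6E)-3,7-dimethyl-9-[(1S,6R)-1,2,6-trimethylcyclohex-2-en-1-yl]nona-2,6-dien-1-yl methanesulfonate (allylic mesylate) | CC1=CCC[C@@H](C)[C@]1(C)CC/C(C)=C/CC/C(C)=C/COS(C)(=O)=O | intermediate
4 | (1S,6R)-1-[(3E,7E)-9-bromo-3,7-dimethylnona-3,7-dien-1-yl]-1,2,6-trimethylcyclohex-2-ene | CC1=CCC[C@@H](C)[C@]1(C)CC/C(C)=C/CC/C(C)=C/CBr | intermediate
5 | hypotaurine (2-aminoethanesulfinic acid) | NCCS(=O)O | starting material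
6 | 1H-pyrazole-1-carboxamidine hydrochloride | Cl.NC(=N)n1cccn1 | starting material
7 | hypotaurocyamine (2-guanidinoethanesulfinic acid, zwitterion; drawn neutral) | NC(N)=NCCS(=O)O | intermediate
8 | agelasidine C hydrobromide | CC1=CCC[C@@H](C)[C@]1(C)CC/C(C)=C/CC/C(C)=C/CS(=O)(=O)CCN=C(N)N.Br | intermediate
9 | agelasidine C, 2-{[(2E,6E)-3,7-dimethyl-9-[(1S,6R)-1,2,6-trimethylcyclohex-2-en-1-yl]nona-2,6-dien-1-yl]sulfonyl}ethylguanidine | CC1=CCC[C@@H](C)[C@]1(C)CC/C(C)=C/CC/C(C)=C/CS(=O)(=O)CCN=C(N)N | target

Total step count: 4 (steps 1, 2 and 4 in line; step 3 makes the side fragment).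
Longest linear sequence: 3 steps (1 → 2 → 4 → 9).

Steps most likely to fail

1. Step 1 (Proposed new method). The cascade may not stop where needed: it may run on through the C6=C7 alkene to bicyclic and tricyclic alcohols, the C11 cation may be quenched by early proton loss or by water before the two shifts, the proton may be lost from a methyl instead of C14, or the pocket may not turn the substrate over at all. The fallback is a chemical synthesis of 2 by known reactions. No numbered compound can serve as its origin, since 1 itself is given up; it sets out from purchased 2-methylcyclohex-2-en-1-one F1 and comes back to the route at 2.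
 - Copper-catalysed asymmetric conjugate addition of Me3Al to F1 (Cu(O2CC4H3S), monovalent copper, with a chiral phosphoramidite, Et2O, −30 °C) with Me3SiOTf trapping should give {[(3R)-2,3-dimethylcyclohex-1-en-1-yl]oxy}trimethylsilane F2.
 - MeLi regenerates the lithium enolate, which allyl bromide should alkylate anti to the neighbouring methyl to give (2S,3R)-2-allyl-2,3-dimethylcyclohexan-1-one F3 (methyls cis).
 - Enolisation on the only enolisable side (KN(SiMe3)2, PhNTf2, THF, −78 °C) gives (5R,6S)-5,6-dimethyl-6-(prop-2-en-1-yl)cyclohex-1-en-1-yl trifluoromethanesulfonate F4.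
 - Me2CuLi replaces the triflate by methyl to give (5R,6S)-1,5,6-trimethyl-6-(prop-2-en-1-yl)cyclohex-1-ene F5.
 - 9-BBN hydroboration of the monosubstituted alkene and NaOH/H2O2 give 3-[(1S,6R)-1,2,6-trimethylcyclohex-2-en-1-yl]propan-1-ol F6.
 - Dess–Martin oxidation gives 3-[(1S,6R)-1,2,6-trimethylcyclohex-2-en-1-yl]propanal F7.
 - Ohira–Bestmann homologation (K2CO3, MeOH) gives (1S,6R)-1-(but-3-yn-1-yl)-1,2,6-trimethylcyclohex-2-ene F8.
 - Zirconium-catalysed methylalumination (Me3Al, Cp2ZrCl2, CH2Cl2) and iodinolysis give (1S,6R)-1-[(3E)-4-iodo-3-methylbut-3-en-1-yl]-1,2,6-trimethylcyclohex-2-ene F9.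
 - Purchased (4-iodobut-1-yn-1-yl)trimethylsilane F10 is converted with zinc dust and LiCl in THF into [4-(trimethylsilyl)but-3-yn-1-yl]zinc iodide F11.
 - Negishi coupling of F9 with F11 (Pd(PPh3)4, THF) gives trimethyl{(5E)-6-methyl-8-[(1S,6R)-1,2,6-trimethylcyclohex-2-en-1-yl]oct-5-en-1-yn-1-yl}silane F12.
 - K2CO3 in MeOH gives (1S,6R)-1-[(3E)-3-methyloct-3-en-7-yn-1-yl]-1,2,6-trimethylcyclohex-2-ene F13.
 - A second methylalumination, then n-BuLi and paraformaldehyde, should give 2 with both alkenes E.

2. Step 4. The water-soluble zwitterion and the lipophilic bromide may not meet in one phase, so that solvolysis of the bromide, O-alkylation of the sulfinate or N-alkylation of partly deprotonated guanidine outruns S-alkylation. The fallback reverses the order of S-alkylation and guanylation; it sets out from 5 and 4 and comes back at 9.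
 - Hypotaurine 5 is N-protected (Fmoc-OSu, NaHCO3, H2O–dioxane) to give sodium 2-({[(9H-fluoren-9-yl)methoxy]carbonyl}amino)ethanesulfinate F14, which is soluble in DMF.
 - S-alkylation with 4 in DMF gives 9H-fluoren-9-ylmethyl N-(2-{[(2E,6E)-3,7-dimethyl-9-[(1S,6R)-1,2,6-trimethylcyclohex-2-en-1-yl]nona-2,6-dien-1-yl]sulfonyl}ethyl)carbamate F15.
 - Piperidine in DMF frees 2-{[(2E,6E)-3,7-dimethyl-9-[(1S,6R)-1,2,6-trimethylcyclohex-2-en-1-yl]nona-2,6-dien-1-yl]sulfonyl}ethan-1-amine F16 without acid.
 - Guanylation with 6 and iPr2NEt in DMF gives agelasidine C hydrochloride F17, which the NaOH wash of step 4 converts into 9.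

3. Step 2. The allylic bromide may ionise, leading to allylic transposition, E/Z erosion or loss of material before it is used. The fallback avoids any allylic halide; it sets out from 2 and comes back at 9, bypassing 3, 4 and 8.
 - Methyl chloroformate and pyridine (CH2Cl2, 0 °C) give methyl (2E,6E)-3,7-dimethyl-9-[(1S,6R)-1,2,6-trimethylcyclohex-2-en-1-yl]nona-2,6-dien-1-yl carbonate F18.
 - Tsuji–Trost allylic sulfonylation with zwitterion 7 (Pd(PPh3)4, zerovalent palladium, DMSO–THF, 25 °C) should give 9 directly. The methoxide released on ionisation takes the guanidinium proton, and the linear sulfone is the thermodynamic regioisomer.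
 - The hazard of this variant is E/Z erosion through π–σ–π isomerisation of the allylpalladium intermediate, to be limited by low temperature and short reaction time.

Further compounds
F1 | step 1 | 2-methylcyclohex-2-en-1-one | CC1=CCCCC1=O
F2 | step 1 | {[(3R)-2,3-dimethylcyclohex-1-en-1-yl]oxy}trimethylsilane | CC1=C(O[Si](C)(C)C)CCC[C@H]1C
F3 | step 1 | (2S,3R)-2-allyl-2,3-dimethylcyclohexan-1-one | O=C1CCC[C@@H](C)[C@]1(C)CC=C
F4 | step 1 | (5R,6S)-5,6-dimethyl-6-(prop-2-en-1-yl)cyclohex-1-en-1-yl trifluoromethanesulfonate | O=S(=O)(OC1=CCC[C@@H](C)[C@]1(C)CC=C)C(F)(F)F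
F5 | step 1 | (5R,6S)-1,5,6-trimethyl-6-(prop-2-en-1-yl)cyclohex-1-ene | CC1=CCC[C@@H](C)[C@]1(C)CC=C
F6 | step 1 | 3-[(1S,6R)-1,2,6-trimethylcyclohex-2-en-1-yl]propan-1-ol | CC1=CCC[C@@H](C)[C@]1(C)CCCO
F7 | step 1 | 3-[(1S,6R)-1,2,6-trimethylcyclohex-2-en-1-yl]propanal | CC1=CCC[C@@H](C)[C@]1(C)CCC=O
F8 | step 1 | (1S,6R)-1-(but-3-yn-1-yl)-1,2,6-trimethylcyclohex-2-ene | CC1=CCC[C@@H](C)[C@]1(C)CCC#C
F9 | step 1 | (1S,6R)-1-[(3E)-4-iodo-3-methylbut-3-en-1-yl]-1,2,6-trimethylcyclohex-2-ene | CC1=CCC[C@@H](C)[C@]1(C)CC/C(C)=C/I
F10 | step 1 | (4-iodobut-1-yn-1-yl)trimethylsilane | C[Si](C)(C)C#CCCI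
F11 | step 1 | [4-(trimethylsilyl)but-3-yn-1-yl]zinc iodide | C[Si](C)(C)C#CCC[Zn]I
F12 | step 1 | trimethyl{(5E)-6-methyl-8-[(1S,6R)-1,2,6-trimethylcyclohex-2-en-1-yl]oct-5-en-1-yn-1-yl}silane | CC1=CCC[C@@H](C)[C@]1(C)CC/C(C)=C/CCC#C[Si](C)(C)C
F13 | step 1 | (1S,6R)-1-[(3E)-3-methyloct-3-en-7-yn-1-yl]-1,2,6-trimethylcyclohex-2-ene | CC1=CCC[C@@H](C)[C@]1(C)CC/C(C)=C/CCC#C
F14 | step 4 | sodium 2-({[(9H-fluoren-9-yl)methoxy]carbonyl}amino)ethanesulfinate | [Na+].[O-]S(=O)CCNC(=O)OCC1c2ccccc2-c2ccccc12
F15 | step 4 | 9H-fluoren-9-ylmethyl N-(2-{[(2E,6E)-3,7-dimethyl-9-[(1S,6R)-1,2,6-trimethylcyclohex-2-en-1-yl]nona-2,6-dien-1-yl]sulfonyl}ethyl)carbamate | CC1=CCC[C@@H](C)[C@]1(C)CC/C(C)=C/CC/C(C)=C/CS(=O)(=O)CCNC(=O)OCC3c4ccccc4-c4ccccc34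
F16 | step 4 | 2-{[(2E,6E)-3,7-dimethyl-9-[(1S,6R)-1,2,6-trimethylcyclohex-2-en-1-yl]nona-2,6-dien-1-yl]sulfonyl}ethan-1-amine | CC1=CCC[C@@H](C)[C@]1(C)CC/C(C)=C/CC/C(C)=C/CS(=O)(=O)CCN
F17 | step 4 | agelasidine C hydrochloride | CC1=CCC[C@@H](C)[C@]1(C)CC/C(C)=C/CC/C(C)=C/CS(=O)(=O)CCN=C(N)N.Cl
F18 | step 2 | methyl (2E,6E)-3,7-dimethyl-9-[(1S,6R)-1,2,6-trimethylcyclohex-2-en-1-yl]nona-2,6-dien-1-yl carbonate | CC1=CCC[C@@H](C)[C@]1(C)CC/C(C)=C/CC/C(C)=C/COC(=O)OC
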